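Thursday's run, 40 mM of solid substrate at 115 °C, reads 0.3% intermediate after 3.00 min and then climbs steadily, so material enters the solution slowly. Monday's run is the colder and smaller one.

| flask | solid substrate | temperature | remark | time |
|---|---|---|---|---|
| Monday's | 10 mM | 85 °C | run made earlier |  |
| Thursday's | 40 mM | 115 °C | run made earlier |  |
| grey | 20 mM | 115 °C |  | 1.0 h |
| ochre | 20 mM | 90 °C |  | 1.0 h |
| violet | 20 mM | 140 °C |  | 1.0 h |

Monday's run (percent of the solid substrate charged)

| time / h | intermediate / % | target / % |
|---|---|---|
| 0.667 | 17.4 | 1.6 |
| 1.00 | 32.5 | 4.0 |
| 1.33 | 41.8 | 6.5 |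
| 2.00 | 52.9 | 14.0 |
| 3.00 | 53.8 | 27.0 |

Thursday's run (percent of the solid substrate charged)

| time / min | intermediate / % | target / % |
|---|---|---|
| 3.00 | 0.3 | 0.5 |
| 10.0 | 3.0 | 0.5 |
| 15.0 | 4.6 | 1.1 |
| 25.0 | 7.4 | 3.0 |
| 40.0 | 11.5 | 7.9 |

(scatter of a reading: 0.5 percentage points)

- the flask with the highest amount of intermediate, in percent of the solid substrate charged ("all alike" if they lie within 1.5 percentage points) (grey / ochre / violet / all alike)
- final intermediate, as a percentage of the solid substrate charged, in grey
- final intermediate, as a percentage of the solid substrate charged, in ochre
- final intermediate, as a percentage of the solid substrate charged, in violet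

- the numbers in the tables scatter by 0.5 percentage points (one standard deviation)
- at the start none of the solid substrate is in solution
- what has only dissolved of solid substrate counts as not reacted
- a reading or a percentage of target counts all its forms, free or not

**Bench rule.** I start from the rule that a rate doubles every 10 degrees. From Monday's 85 °C to Thursday's 115 °C that means 3 doublings, a factor of 8. Let k be the target gained per hour for each unit of intermediate standing, read between the last two readings of a run. Monday's run gives 0.244 h⁻¹ and Thursday's gives 2.07 h⁻¹. These are net readings, and their factor is 8.48 against the rule's 8.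

**Where it stops.** Now take the feed, the gain in intermediate plus target in mM per hour. Monday's run reads 4.42 mM h⁻¹ and Thursday's reads 14.4 mM h⁻¹. That factor of 3.26 falls short of 8, although Thursday's charge was also larger by a factor of 4.00. So I do not scale the feed with temperature.

**Feed share.** I carry the feed share F = 72.0%, the part of a 20 mM charge that Thursday's feed brings in over the asked time. At that feed the charge needs 1.39 h to come in, while the inverse of Thursday's net k reads 0.483 h at 115 °C, so there I take the feed as the rate-limiting step. My own reckoning is that grey and violet each have about F of their charge turned to intermediate or beyond at the asked time. It does not give the split between the two.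

**The forecast.** It names grey, with grey at 23% (17% to 30%), ochre at 21% (14% to 33%) and violet at 4% (0.5% to 13%). Of violet it says “the solid is nearly exhausted by one hour”, where my flat feed differs.

**The result.** The highest is grey: grey 26.4%, ochre 22.2%, violet 20.9%, which is 17 percentage points above the forecast. At 1.00 h solid substrate stands at 25.2% in grey and 26.3% in violet, despite 115 °C against 140 °C. Against F of 72.0%, conversion reaches 59.9% in grey and 56.5% in violet, both less than F.

    starting material ⇌ intermediate (K = 7.10, k = 0.0204 min⁻¹, Ea = 105 kJ mol⁻¹, ΔH = −43.0 kJ mol⁻¹)
    intermediate ⇌ target (K = 1.00, k = 0.00766 min⁻¹, Ea = 105 kJ mol⁻¹, ΔH = −20.0 kJ mol⁻¹)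
    crystals ⇌ target, rate k3*(cs3 - [target]) while solid is left; crystals form when [target] > cs3 (solubility = 0.790 mM, k = 0.178 min⁻¹)
    solid substrate ⇌ starting material, rate k4*(cs4 - [starting material]) while solid is left; crystals form when [starting material] > cs4 (solubility = 13.0 mM, k = 0.0230 min⁻¹)
    starting material + target → side product (k = 0.130 M⁻¹ min⁻¹, Ea = 60.0 kJ mol⁻¹)
    (constants at 90 °C)

**Second flask.** Grey read at 4.0 h: F puts the charge in by 1.39 h, earlier than that reading. The computed flask holds 0% solid substrate, 89.3% target and 6.27% intermediate.

The runs are calculated for an exercise, and the scatter is random.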